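**Retrosynthetic overview**

1. The target 15 comes from its tetrakis-MOM ether 14 by acid cleavage of the four acetals in the last step.
2. 14 is cut at both C(beta)–C(aryl) bonds at once. The strategy rests on each enone (carbonyls on C1 of ring A and C1 of ring C) ending at its beta carbon in the same 4-hydroxyphenyl ring (rings B and D), so both outer rings can be attached in one operation to the bis(acryloyl) core 11 using two molecules of aryl iodide 13.
3. 11 comes from dialdehyde 8 by addition of two molecules of vinylmagnesium bromide, one at each formyl carbon, and oxidation of both carbinols.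
4. 8 is cut at the diaryl ether C5(ring A)–O–C4(ring C) into aryl iodide 3 (from 1) and phenol 7 (from 4), joined by copper-mediated C–O coupling.
5. No ring is formed anywhere in the route; the four benzene rings are bought in 1, 4 and two molecules of 12.

Key step: step 10

Remark: ring A is the 2-hydroxy-4-methoxy-5-aryloxyphenyl ketone ring, ring C the 2-hydroxy-4-aryloxyphenyl ketone ring, and rings B and D are the 4-hydroxyphenyl rings.
Remark: in the twofold steps 7, 8, 10 and 11 both like groups react under one set of conditions. Step 7 consumes two molecules of 9 per molecule of 8 and step 10 two molecules of 13 per molecule of 11. Half-reacted species and the salts present before work-up should not accumulate and are not numbered.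

**Route**

Step 1
Reactants: 1 2-hydroxy-4-methoxybenzaldehyde
Product: 2 2-hydroxy-5-iodo-4-methoxybenzaldehyde
Conditions: NIS (1.05 equiv), TFA (cat.), MeCN, 0 °C to rt
Reagents that add atoms: N-iodosuccinimide, O=C1CCC(=O)N1I
Why: Electrophilic aromatic iodination with acid-activated NIS should go to C5, which is para to the free hydroxyl, ortho to the methoxy group and less crowded than C3 between the two oxygens; the iodide is chosen over the bromide because it is the more reactive partner for the copper-mediated etherification in step 6.

Step 2
Reactants: 2 2-hydroxy-5-iodo-4-methoxybenzaldehyde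
Product: 3 5-iodo-4-methoxy-2-(methoxymethoxy)benzaldehyde
Conditions: MOMCl (1.5 equiv), K2CO3, acetone, reflux
Reagents that add atoms: chloromethyl methyl ether, COCCl
Why: Williamson-type O-alkylation of the phenoxide with the reactive alpha-chloro ether gives the MOM acetal, which removes the only nucleophilic OH of the ring A fragment so that it cannot couple with itself in step 6 or add to the enone later.

Step 3
Reactants: 4 2,4-dihydroxybenzaldehyde
Product: 5 4-(allyloxy)-2-hydroxybenzaldehyde
Conditions: allyl bromide (1.1 equiv), KHCO3 (1.5 equiv), MeCN, 60 °C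
Reagents that add atoms: allyl bromide, C=CCBr
Why: Regioselective Williamson etherification, since the C4 hydroxyl para to the aldehyde is the more acidic one and is not held in the hydrogen bond to the carbonyl, so the weak base KHCO3 should ionise only this position.

Step 4
Reactants: 5 4-(allyloxy)-2-hydroxybenzaldehyde
Product: 6 4-(allyloxy)-2-(methoxymethoxy)benzaldehyde
Conditions: MOMCl (1.5 equiv), K2CO3, acetone, reflux
Reagents that add atoms: chloromethyl methyl ether, COCCl
Why: Williamson-type MOM protection in which the stronger carbonate base ionises the chelated C2 hydroxyl, while the allyl ether and the non-enolisable aldehyde are inert.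

Step 5
Reactants: 6 4-(allyloxy)-2-(methoxymethoxy)benzaldehyde
Product: 7 4-hydroxy-2-(methoxymethoxy)benzaldehyde
Conditions: Pd(PPh3)4 (2 mol%), K2CO3 (3 equiv), MeOH, rt; aq. NH4Cl work-up
Reagents that add atoms: none
Why: Tsuji–Trost-type deallylation in which zerovalent palladium ionises the allyl aryl ether to an allyl complex of divalent palladium and a stabilised 4-formylphenoxide, and methoxide captures the allyl group, leaving the MOM acetal and the aldehyde untouched.

Step 6
Reactants: 3 5-iodo-4-methoxy-2-(methoxymethoxy)benzaldehyde; 7 4-hydroxy-2-(methoxymethoxy)benzaldehyde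
Product: 8 5-[4-formyl-3-(methoxymethoxy)phenoxy]-4-methoxy-2-(methoxymethoxy)benzaldehyde
Conditions: CuI (10 mol%), picolinic acid (20 mol%), K3PO4 (2 equiv), DMSO, 90 °C
Reagents that add atoms: none
Why: Ullmann-type diaryl ether synthesis in which the phenoxide of 7 binds picolinate-ligated monovalent copper, the C–I bond of 3 adds oxidatively and C–O reductive elimination joins C5 of ring A to the C4 oxygen of ring C; each partner has a single reactive site, so only one ether can form.

Step 7
Reactants: 8 5-[4-formyl-3-(methoxymethoxy)phenoxy]-4-methoxy-2-(methoxymethoxy)benzaldehyde; 9 vinylmagnesium bromide (2.6 equiv)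
Product: 10 1-[5-[4-(1-hydroxyprop-2-enyl)-3-(methoxymethoxy)phenoxy]-4-methoxy-2-(methoxymethoxy)phenyl]prop-2-en-1-ol (mixture of diastereomers)
Conditions: THF, −78 to 0 °C; aq. NH4Cl work-up
Reagents that add atoms: none
Why: Twofold Grignard 1,2-addition in which one molecule of 9 adds to each of the two non-enolisable aryl aldehydes, assisted by chelation of magnesium to the neighbouring MOM oxygen, the small excess ensuring that no mono-adduct remains; the two new carbinol centres are formed without control and are erased by the oxidation in step 8.

Step 8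
Reactants: 10 1-[5-[4-(1-hydroxyprop-2-enyl)-3-(methoxymethoxy)phenoxy]-4-methoxy-2-(methoxymethoxy)phenyl]prop-2-en-1-ol
Product: 11 1-[4-methoxy-2-(methoxymethoxy)-5-[3-(methoxymethoxy)-4-(prop-2-enoyl)phenoxy]phenyl]prop-2-en-1-one
Conditions: activated MnO2 (excess), CH2Cl2, rt; filtered, concentrated cold with a trace of BHT and used at once
Reagents that add atoms: none
Why: Activated MnO2 oxidises alcohols that are both benzylic and allylic to the ketones under neutral conditions, so the acid-labile MOM acetals survive and over-oxidation is not possible.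

Step 9
Reactants: 12 4-iodophenol
Product: 13 1-iodo-4-(methoxymethoxy)benzene
Conditions: MOMCl (1.3 equiv), K2CO3, acetone, rt to reflux
Reagents that add atoms: chloromethyl methyl ether, COCCl
Why: Williamson-type MOM protection of an unhindered phenoxide; masking this phenol keeps a phenoxide from adding in a conjugate sense to the vinyl ketones in step 10.

Step 10
Reactants: 11 1-[4-methoxy-2-(methoxymethoxy)-5-[3-(methoxymethoxy)-4-(prop-2-enoyl)phenoxy]phenyl]prop-2-en-1-one; 13 1-iodo-4-(methoxymethoxy)benzene (2.5 equiv)
Product: 14 (E)-1-[4-methoxy-2-(methoxymethoxy)-5-[3-(methoxymethoxy)-4-[(E)-3-[4-(methoxymethoxy)phenyl]prop-2-enoyl]phenoxy]phenyl]-3-[4-(methoxymethoxy)phenyl]prop-2-en-1-one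
Conditions: Pd(OAc)2 (10 mol%), Bu4NCl (2 equiv), NaHCO3 (5 equiv), BHT (trace), DMF, 50 °C, N2, dark
Reagents that add atoms: none
Why: This is a Mizoroki–Heck reaction run twice on one substrate under ligand-free Jeffery conditions: zerovalent palladium formed in the flask from Pd(OAc)2 inserts into the C–I bond of 13 to give an aryl iodide complex of divalent palladium, the terminal alkene of an acryloyl group inserts syn with the aryl group going to the unsubstituted beta carbon, and syn beta-hydride elimination releases the conjugated enone while NaHCO3 takes up HI and returns zerovalent palladium. The closest known reaction type is the Heck arylation of aryl vinyl ketones with aryl iodides to chalcones, applied here to two enones in one molecule. No ring is closed and no stereocentre is formed. The step needs beta-regioselectivity and E geometry: the polarised, monosubstituted enone should take the aryl group at its terminal carbon for electronic and steric reasons, and syn elimination from the less strained rotamer should give the E-alkene at both sites. The MOM ethers on C2 of rings A and C block oxa-Michael closure to chromanones, and the MOM ether on 13 blocks phenoxide addition to the vinyl ketone. A hydride-free inorganic base, the low temperature allowed by the ammonium salt and a radical inhibitor should hold back reductive conjugate arylation and polymerisation of 11.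

Step 11
Reactants: 14 (E)-1-[4-methoxy-2-(methoxymethoxy)-5-[3-(methoxymethoxy)-4-[(E)-3-[4-(methoxymethoxy)phenyl]prop-2-enoyl]phenoxy]phenyl]-3-[4-(methoxymethoxy)phenyl]prop-2-en-1-one
Product: 15 (E)-1-[2-hydroxy-5-[3-hydroxy-4-[(E)-3-(4-hydroxyphenyl)prop-2-enoyl]phenoxy]-4-methoxyphenyl]-3-(4-hydroxyphenyl)prop-2-en-1-one (target)
Conditions: 3 M aq. HCl, MeOH/THF, 50 °C, dark, stopped at full conversion
Reagents that add atoms: none
Why: Acid-catalysed acetal exchange with methanol cleaves all four MOM ethers through oxocarbenium ions, while the diaryl ether, the aryl methyl ether and the E-enones are stable to dilute acid and the freed C2 hydroxyls are held in hydrogen bonds to the ketones.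

**Compound list**

1 | 2-hydroxy-4-methoxybenzaldehyde | COc1ccc(C=O)c(O)c1 | starting material
2 | 2-hydroxy-5-iodo-4-methoxybenzaldehyde | COc1cc(O)c(C=O)cc1I | intermediate
3 | 5-iodo-4-methoxy-2-(methoxymethoxy)benzaldehyde | COc1cc(OCOC)c(C=O)cc1I | intermediate
4 | 2,4-dihydroxybenzaldehyde | O=Cc1ccc(O)cc1O | starting material
5 | 4-(allyloxy)-2-hydroxybenzaldehyde | C=CCOc1ccc(C=O)c(O)c1 | intermediate
6 | 4-(allyloxy)-2-(methoxymethoxy)benzaldehyde | C=CCOc1ccc(C=O)c(OCOC)c1 | intermediate
7 | 4-hydroxy-2-(methoxymethoxy)benzaldehyde | COCOc1cc(O)ccc1C=O | intermediate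
8 | 5-[4-formyl-3-(methoxymethoxy)phenoxy]-4-methoxy-2-(methoxymethoxy)benzaldehyde | COc1cc(OCOC)c(C=O)cc1Oc1ccc(C=O)c(OCOC)c1 | intermediate
9 | vinylmagnesium bromide | C=C[Mg]Br | starting material
10 | 1-[5-[4-(1-hydroxyprop-2-enyl)-3-(methoxymethoxy)phenoxy]-4-methoxy-2-(methoxymethoxy)phenyl]prop-2-en-1-ol, mixture of diastereomers | COc1cc(OCOC)c(C(O)C=C)cc1Oc1ccc(C(O)C=C)c(OCOC)c1 | intermediate
11 | 1-[4-methoxy-2-(methoxymethoxy)-5-[3-(methoxymethoxy)-4-(prop-2-enoyl)phenoxy]phenyl]prop-2-en-1-one | COc1cc(OCOC)c(C(=O)C=C)cc1Oc1ccc(C(=O)C=C)c(OCOC)c1 | intermediate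
12 | 4-iodophenol | Oc1ccc(I)cc1 | starting material
13 | 1-iodo-4-(methoxymethoxy)benzene | COCOc1ccc(I)cc1 | intermediate
14 | tetrakis-MOM ether of the target, both alkenes E | COc1cc(OCOC)c(C(=O)/C=C/c2ccc(OCOC)cc2)cc1Oc1ccc(C(=O)/C=C/c2ccc(OCOC)cc2)c(OCOC)c1 | intermediate
15 | (E)-1-[2-hydroxy-5-[3-hydroxy-4-[(E)-3-(4-hydroxyphenyl)prop-2-enoyl]phenoxy]-4-methoxyphenyl]-3-(4-hydroxyphenyl)prop-2-en-1-one | COc1cc(O)c(C(=O)/C=C/c2ccc(O)cc2)cc1Oc1ccc(C(=O)/C=C/c2ccc(O)cc2)c(O)c1 | target

**Step count**

Total: 11 steps. Longest linear sequence: 8 steps (4 → 5 → 6 → 7 → 8 → 10 → 11 → 14 → 15; steps 3, 4, 5, 6, 7, 8, 10, 11).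

**Steps most likely to fail**

1. Step 10. Polymerisation of the bis(vinyl ketone) or stalling after the first arylation may outrun the Heck cycle. The fallback avoids vinyl ketones altogether and so also covers loss of 11 during its isolation in step 8. It sets out from dialdehyde 8: addition of methylmagnesium bromide in THF should give the bis(1-hydroxyethyl) compound F1, and oxidation with activated MnO2 should give the bis(methyl ketone) F2. A twofold Claisen–Schmidt condensation of F2 with purchased 4-(methoxymethoxy)benzaldehyde F3 (KOH, EtOH, rt) should then give both E-enones and return to the route at 14.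

2. Step 6. The C–O coupling may be slow because the phenoxide of 7 is electron-poor and the iodide of 3 is flanked by a methoxy group, so that protodeiodination or catalyst deactivation takes over. The fallback reverses the polarity of the ether formation and sets out from 3. Miyaura borylation (B2pin2, PdCl2(dppf), KOAc, dioxane, 80 °C) should give the pinacol boronate F4, and oxidation with NaBO3·4H2O in THF/water at rt should give the ring A phenol, 5-hydroxy-4-methoxy-2-(methoxymethoxy)benzaldehyde F5. Purchased 4-fluoro-2-hydroxybenzaldehyde F6 is protected with MOMCl and K2CO3 to give 4-fluoro-2-(methoxymethoxy)benzaldehyde F7. Nucleophilic aromatic substitution of the fluoride para to the aldehyde in F7 by the phenoxide of F5 (K2CO3, DMF, 100 °C) returns to the route at 8.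

3. Step 11. During the time needed to cleave the two unactivated aryl MOM ethers on rings B and D, the freed C2 hydroxyls may add to the enones under acid (closure to flavanones). The fallback needs only the two chelation-activated MOM ethers to be cleaved. It sets out from 11 and unprotected 4-iodophenol 12, coupled under the conditions of step 10, where the weak base NaHCO3 should keep the phenoxide concentration low. This should give the bis-MOM bichalcone F8, which has free hydroxyls on rings B and D and MOM ethers only on C2 of rings A and C. These two MOM groups sit ortho to the ketones and should be lost under much milder acid (dilute HCl in MeOH at rt), returning to the route at the target 15.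

**Further compounds**

F1 | step 10 | 1-[5-[4-(1-hydroxyethyl)-3-(methoxymethoxy)phenoxy]-4-methoxy-2-(methoxymethoxy)phenyl]ethanol | COc1cc(OCOC)c(C(C)O)cc1Oc1ccc(C(C)O)c(OCOC)c1
F2 | step 10 | 1-[5-[4-acetyl-3-(methoxymethoxy)phenoxy]-4-methoxy-2-(methoxymethoxy)phenyl]ethanone | COc1cc(OCOC)c(C(C)=O)cc1Oc1ccc(C(C)=O)c(OCOC)c1
F3 | step 10 | 4-(methoxymethoxy)benzaldehyde | COCOc1ccc(C=O)cc1
F4 | step 6 | 4-methoxy-2-(methoxymethoxy)-5-(4,4,5,5-tetramethyl-1,3,2-dioxaborolan-2-yl)benzaldehyde | COc1cc(OCOC)c(C=O)cc1B1OC(C)(C)C(C)(C)O1
F5 | step 6 | 5-hydroxy-4-methoxy-2-(methoxymethoxy)benzaldehyde | COc1cc(OCOC)c(C=O)cc1O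
F6 | step 6 | 4-fluoro-2-hydroxybenzaldehyde | O=Cc1ccc(F)cc1O
F7 | step 6 | 4-fluoro-2-(methoxymethoxy)benzaldehyde | COCOc1cc(F)ccc1C=O
F8 | step 11 | (E)-3-(4-hydroxyphenyl)-1-[5-[4-[(E)-3-(4-hydroxyphenyl)prop-2-enoyl]-3-(methoxymethoxy)phenoxy]-4-methoxy-2-(methoxymethoxy)phenyl]prop-2-en-1-one | COc1cc(OCOC)c(C(=O)/C=C/c2ccc(O)cc2)cc1Oc1ccc(C(=O)/C=C/c2ccc(O)cc2)c(OCOC)c1
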